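When I read Tuesday's run at 2.3 min, c(target) stood at 28.7 mM, an early rate of 12.5 mM min⁻¹. Between the fourth and last readings, with 35.6% of the starting material turned by the end, the rate was still 10.2 mM min⁻¹, or 0.816 of the early one.

| flask | starting material | partner | catalyst | target | time |
|---|---|---|---|---|---|
| Tuesday's | 250 mM | 250 mM | 25.0 mM |  |  |
| Sunday's | 250 mM | 250 mM | 25.0 mM | 75.0 mM |  |
| Friday's | 83.0 mM | 750 mM | 25.0 mM |  | 7.9 min |

| run | time / min | [target] / mM |
|---|---|---|
| Tuesday's run | 1.1 | 14.7 |
| Tuesday's run | 2.3 | 28.7 |
| Tuesday's run | 3.4 | 39.7 |
| Tuesday's run | 4.5 | 54.3 |
| Tuesday's run | 5.6 | 63.2 |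
| Tuesday's run | 6.8 | 77.7 |
| Tuesday's run | 7.9 | 89.1 |
| Sunday's run | 1.1 | 87.1 |
| Sunday's run | 2.3 | 101.3 |
| Sunday's run | 3.4 | 112.9 |
| Sunday's run | 4.5 | 123.7 |
| Sunday's run | 5.6 | 134.3 |
| Sunday's run | 6.8 | 145.7 |
| Sunday's run | 7.9 | 155.0 |

(readings scatter by 1 mM)

- target in the Friday's run at 7.9 min, as a share of the starting material charged

- Overall: starting material + partner -> target, with catalyst as catalyst.
- Constant volume, constant temperature.
- The analysis sees a species whether free or bound.
- "The second partner" is partner.

I set two times side by side for Friday's flask. One was the time asked, 7.9 min. The other I took from Friday's charge and Tuesday's early rate, which gave 6.65 min; I called this the clearing time, the charge of starting material divided by the early rate. Their ratio was 1.19, the time asked being longer than the clearing time. I assumed, without a run to test it, that Friday's flask would start at Tuesday's rate. Its starting material was the limiting reagent, and turning the whole charge would use 11.1% of the partner. That did not make the rate first order in starting material, so it was a bare assumption of mine that the rate in Friday's flask would fall in proportion to c(starting material), with the clearing time as its time constant. That gave a share of 69.5%. The forecast reached 70% by another road, a saturation rate law, and it warned: “These runs cannot separate Ka from Kb”.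

Friday's flask gave 74.2%, so the forecast stood within its tolerance.

    catalyst + starting material ⇌ catalyst-substrate complex, settled at all times (8.380 M⁻¹)
    catalyst-substrate complex + partner ⇌ ternary complex, settled at all times (77.80 M⁻¹)
    ternary complex → target + catalyst (0.7200 min⁻¹)
    2 partner ⇌ idle reagent dimer, settled at all times (38.10 M⁻¹)
    target + partner → side product (0.3696 M⁻¹ min⁻¹)

In this scheme, the joining of two partner to idle reagent dimer moves the readings by 7.0 times the scatter, root mean square. Put through my assumed exponential, Friday's share corresponds to a clearing time of 5.83 min instead of 6.65 min, which is 0.877 of it. Scaled to Tuesday's charge, the clearing time is 20.0 min, and the same exponential puts half of that charge at 13.9 min; Tuesday's run reached that point at 12.1 min, which is 0.871 of the reckoned time.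

(The runs are simulated for substances that don't exist; the scatter is artificial.)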